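**Plan**

Retrosynthesis: the C8 ester, the C3 acetate and C12 (CO on a C11 enol triflate) come off first. Ring B is then cut at C6–C7 and C9–C10 into an acetoacetyl C7–C8–C9 unit and the ring-A keto carbonate 7, which goes back to (S)-carvone.
Enabling feature: in ring B the C10 carbinol lies β to the C8 oxygen (aldol retron) and C7 lies between C8 and C11 (1,3-dicarbonyl retron), so C7–C8–C9 is an acetone α,α′-dianion. In ring A the C3 oxygen and the C6–C7 bond are cis-1,4 across C4=C5, the mark of a Pd π-allyl opened from a C3,C4-carbonate next to C5=C6.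
Forward: ring A is kept from carvone (its isopropenyl C=C is cleaved to the C10 ketone) and ring B arises in one flask in step 7. C8 is then reduced, C11 becomes methyl ketone and enol triflate, O3 and O8 are acylated, CO gives C12, and the side-chain diol is unmasked.
Stereochemistry: C1 comes from carvone and C3 from a cis-selective Luche reduction. The C4–O bond is set by OH-directed epoxidation and relayed to C6 by double inversion at Pd. C7 and C10 are set by A1,3 strain in the closing enamine, C8 by hydride attack anti to the axial C14 methyl, and the side-chain E-alkene by a cis ring alkene.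

Key step: step 7

Remark: cadinane locants are used for all intermediates. Ring A is C1–C6 (O on C3, methyl on C4, C4=C5); ring B is C1, C6–C10 (C11–C13 on C7, O on C8, methyl C14 and OH on C10). β is the face of ring A that carries the C3 oxygen, and the SMILES strings are decisive. Compound 20 is racemic; its stereocentres vanish in step 14.

Step 1
Reactants: 1 (S)-(+)-carvone
Product: 2 (+)-cis-carveol, (1S,5S)-2-methyl-5-(prop-1-en-2-yl)cyclohex-2-en-1-ol (3β-OH cis to the C1 isopropenyl group)
Conditions: NaBH4, CeCl3·7H2O, MeOH, −20 °C
Reagents that add atoms: none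
Why: Luche 1,2-reduction, in which axial hydride attack on the half-chair with equatorial isopropenyl group should give the pseudo-equatorial 3β-alcohol cis to C1 and leave both alkenes untouched.

Step 2
Reactants: 2 (+)-cis-carveol
Product: 3 4β,5β-epoxy alcohol (epoxide cis to the 3β-OH and to the isopropenyl group)
Conditions: VO(acac)2 (cat.), t-BuOOH, CH2Cl2, 0 °C
Reagents that add atoms: tert-butyl hydroperoxide, CC(C)(C)OO
Why: Hydroxyl-directed vanadium-catalysed epoxidation should deliver oxygen to C4=C5 on the face of the allylic C3–OH (β) and spare the remote isopropenyl alkene.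

Step 3
Reactants: 3 4β,5β-epoxy alcohol
Product: 4 5α-(phenylselanyl)-3β,4β-diol (4α-methyl, 1β-isopropenyl)
Conditions: PhSeSePh, NaBH4, EtOH, 0 → 60 °C
Reagents that add atoms: diphenyl diselenide, c1ccc(cc1)[Se][Se]c1ccccc1
Why: SN2 epoxide opening by benzeneselenolate at the less substituted C5 follows the trans-diaxial (Fürst–Plattner) path, which is open because the epoxide oxygen is cis to the equatorial isopropenyl group, so C5 is inverted and the 4β tertiary alcohol is kept.

Step 4
Reactants: 4 5α-(phenylselanyl)-3β,4β-diol
Product: 5 selenide 3β,4β-cyclic carbonate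
Conditions: CDI, DMAP (cat.), toluene, 80 °C
Reagents that add atoms: 1,1′-carbonyldiimidazole, O=C(n1ccnc1)n1ccnc1
Why: Carbonylation of the cis-diol (acyl imidazolide at the secondary OH, then five-membered ring closure by the tertiary OH) installs the allylic leaving group as a temporary ring without touching a stereocentre.

Step 5
Reactants: 5 selenide 3β,4β-cyclic carbonate
Product: 7 keto vinyl carbonate (1β-acetyl-4α-methylcyclohex-5-ene-3β,4β-diyl carbonate), via selenoxide methyl ketone 6 (not isolated)
Conditions: O3, pyridine, CH2Cl2, −78 °C; Ar purge; then 23 °C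
Reagents that add atoms: ozone, [O-][O+]=O
Why: Ozone cleaves the only alkene present (pyridine-mediated reductive ozonolysis, isopropenyl to C10 methyl ketone) and oxidises the selenide to selenoxide 6, whose syn-elimination on warming can only run towards C6 (C4 bears no H), so C5=C6 appears after the ozone is gone.

Step 6
Reactants: 8 N-methoxy-N-methyl-3-oxobutanamide
Product: 9 (E)-N-methoxy-N-methyl-3-(pyrrolidin-1-yl)but-2-enamide
Conditions: pyrrolidine, 4 Å MS, toluene, 23 → 60 °C; excess amine removed in vacuo
Reagents that add atoms: pyrrolidine, C1CCNC1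
Why: Condensation of a β-keto amide with a secondary amine should give the conjugated push–pull enaminone, driven by removal of water.

Step 7
Reactants: 7 keto vinyl carbonate; 9 (E)-N-methoxy-N-methyl-3-(pyrrolidin-1-yl)but-2-enamide
Product: 12 cis-decalin β-keto Weinreb amide (H1α, H6α, 3β-OH, 7α-carboxamide, 8-oxo, 10β-OH, 10α-methyl, C4=C5), via C7-allylated enaminone 10 (not isolated), via cyclised enaminone ketol 11 (not isolated)
Conditions: Pd(PPh3)4 (5 mol %), THF, 0 → 23 °C; then AcOH (0.5 equiv), 40 °C; then aq. NaOAc–AcOH buffer, 23 °C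
Reagents that add atoms: water, O
Why: Proposed new method: Pd(0) ionises the tertiary allylic C4–O bond of 7 anti to the carbonate (Pd on the α-face), CO2 is lost, and the neutral push–pull enamine 9 attacks the less substituted π-allyl terminus C6 with its β-carbon C7 anti to Pd, the unmasked C3 alkoxide taking the proton of the iminium ion to give 10; mild acid then lets the enamine double bond move from C7=C8 to C8=C9, and this α′-enamine adds to the C10 ketone (11) before aqueous buffer hydrolyses the vinylogous amide to 12. The closest known reaction types are the Tsuji–Trost cis-1,4-opening of cyclic vinyl epoxides and carbonates by soft carbon nucleophiles including enamines, the α,α′-annulation of ketone enamines with 1,3-bis-electrophiles, and the enamine aldol cyclisation of the Hajos–Parrish type; new is their union on a π-allyl/ketone bis-electrophile. Ring B closes in the 6-(enolendo)-exo-trig mode through a chair. C6 is set by double inversion at Pd (C7 enters on the β-face, cis-1,4 to O3 and cis to the carvone-derived C1 acetyl group, hence the cis ring fusion), while C7 and C10 are set by allylic 1,3-strain in the C8=C9 pyrrolidine enamine, which holds the C7 carboxamide axial (α) and therefore C5 axial (β) on the nascent ring, so that methyl C14 takes the equatorial (α) and O10 the axial (β) site, helped by a hydrogen bond from the cis-1,3 C3–OH. The step needs attack at C6 rather than C4 (C4 is quaternary and flanked by the alkoxide) and the [3+3] closure C9→C10 rather than the Robinson-type closure C14→C8 that a free β-keto amide would favour: C8 is an enamine carbon and never a free ketone until work-up, and no free amine is present to enolise C10 towards C14 or C1, which also guards the C1 stereocentre.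

Step 8
Reactants: 12 cis-decalin β-keto Weinreb amide
Product: 13 3β,8α,10β-triol Weinreb amide
Conditions: NaBH4, MeOH–CH2Cl2, −78 → −40 °C
Reagents that add atoms: none
Why: Ketone-selective borohydride reduction under steric approach control: in the preferred cis-decalin conformer (C10 equatorial on ring A) the axial C14 methyl screens the α-face of C8, so hydride should enter from the β-face to give the 8α alcohol, while the equilibrating C7 reacts as the epimer with the carboxamide equatorial and trans to C5.

Step 9
Reactants: 13 3β,8α,10β-triol Weinreb amide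
Product: 14 3β,8α,10β-triol 7α-methyl ketone
Conditions: MeMgBr (excess), THF, 0 → 23 °C; aq. NH4Cl
Reagents that add atoms: methylmagnesium bromide, C[Mg]Br
Why: Weinreb ketone synthesis, in which the three hydroxyls are masked as magnesium alkoxides and the chelated tetrahedral intermediate stops the addition at the C11 methyl ketone.

Step 10
Reactants: 14 3β,8α,10β-triol 7α-methyl ketone
Product: 15 tris(trimethylsilyl) ether of 14
Conditions: N-(trimethylsilyl)imidazole, CH2Cl2, 23 °C
Reagents that add atoms: N-(trimethylsilyl)imidazole, C[Si](C)(C)n1ccnc1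
Why: Non-basic silylation covers all three hydroxyls, the tertiary one included, without enolising the ketone, and turns the β-oxygen at C8 into a poor leaving group for the next step.

Step 11
Reactants: 15 tris(trimethylsilyl) ether of 14
Product: 17 3β,8α,10β-triol C11 enol triflate, via tris-TMS enol triflate 16 (not isolated)
Conditions: KHMDS, THF, −78 °C; PhNTf2, −78 → −20 °C; aq. NH4Cl; then citric acid, MeOH, 0 → 23 °C
Reagents that add atoms: N-phenylbis(trifluoromethanesulfonimide), O=S(=O)(N(c1ccccc1)S(=O)(=O)C(F)(F)F)C(F)(F)F
Why: Kinetic deprotonation of the methyl ketone at the unhindered CH3 (C13) and O-triflation give the terminal enol triflate with C7 untouched, and mild acidic methanolysis then strips the three TMS ethers.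

Step 12
Reactants: 17 3β,8α,10β-triol C11 enol triflate
Product: 18 3β-acetate of 17
Conditions: Ac2O (1.1 equiv), pyridine, CH2Cl2, 0 °C
Reagents that add atoms: acetic anhydride, CC(=O)OC(C)=O
Why: Site-selective acetylation should pick the unhindered allylic 3β-OH over the 8α-OH, which is flanked by C7 and syn-axial to C14, and over the tertiary 10β-OH.

Step 13
Reactants: 19 2,2-dimethyl-4,7-dihydro-1,3-dioxepine
Product: 20 (±)-trans-5,6-dibromo-2,2-dimethyl-1,3-dioxepane
Conditions: Br2, CH2Cl2, −20 °C
Reagents that add atoms: bromine, BrBr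
Why: Anti addition of bromine to the cis ring alkene through a bromonium ion.

Step 14
Reactants: 20 (±)-trans-5,6-dibromo-2,2-dimethyl-1,3-dioxepane
Product: 21 5-bromo-2,2-dimethyl-4,7-dihydro-1,3-dioxepine
Conditions: DBU, THF, 60 °C
Reagents that add atoms: none
Why: E2 dehydrobromination removes the more acidic H geminal to bromine and should give the vinyl bromide, whose alkene is cis by ring constraint.

Step 15
Reactants: 21 5-bromo-2,2-dimethyl-4,7-dihydro-1,3-dioxepine
Product: 22 2,2-dimethyl-4,7-dihydro-1,3-dioxepine-5-carboxylic acid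
Conditions: Pd(OAc)2 (cat.), dppf, CO (1 atm), Et3N, DMF–H2O, 70 °C
Reagents that add atoms: carbon monoxide, [C-]#[O+]; water, O
Why: Heck-type hydroxycarbonylation of a vinyl bromide (oxidative addition, CO insertion, hydrolysis of the acyl palladium) proceeds with retention of alkene geometry.

Step 16
Reactants: 22 2,2-dimethyl-4,7-dihydro-1,3-dioxepine-5-carboxylic acid; 18 3β-acetate of 17
Product: 24 8α-(dioxepine-5-carbonyloxy) 3β-acetate enol triflate, via Yamaguchi mixed anhydride 23 (not isolated)
Conditions: 2,4,6-Cl3C6H2COCl, Et3N, toluene, 23 °C; then 18, DMAP, toluene, 40 °C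
Reagents that add atoms: none
Why: Yamaguchi esterification can reach only the 8α-OH (O3 is acetylated, O10 tertiary), the ring flip of the cis-decalin offers this hydroxyl in an equatorial position, and no carbonyl group stands β to C8–O, so E1cB loss of the new ester is excluded.

Step 17
Reactants: 24 8α-(dioxepine-5-carbonyloxy) 3β-acetate enol triflate
Product: 25 acetonide-protected C12 acid
Conditions: Pd(OAc)2 (cat.), dppf, CO (1 atm), Et3N, DMF–H2O, 23 → 40 °C
Reagents that add atoms: carbon monoxide, [C-]#[O+]; water, O
Why: Pd-catalysed hydroxycarbonylation of the vinyl triflate builds the α-substituted acrylic acid directly, the triflate should add to Pd(0) faster than the hindered allylic acetate, and the acylated O8 cannot lactonise.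

Step 18
Reactants: 25 acetonide-protected C12 acid
Product: 26 target CNP0468194.1
Conditions: AcOH–H2O–THF (3:1:1), 23 °C
Reagents that add atoms: none
Why: Mild acid hydrolysis of the labile seven-membered isopropylidene ketal frees both primary alcohols, leaves the esters, the allylic acetate and the tertiary alcohol, and shows the E-alkene because the two CH2O groups were cis in the ring.

**Compound list**

1 | (S)-(+)-carvone | C1C=C(C)C(=O)C[C@H]1C(C)=C | starting material
2 | (+)-cis-carveol | C1C=C(C)[C@@H](O)C[C@H]1C(C)=C | intermediate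
3 | 4β,5β-epoxy alcohol | C1[C@H]2O[C@@]2(C)[C@@H](O)C[C@H]1C(C)=C | intermediate
4 | 5α-(phenylselanyl)-3β,4β-diol | C1[C@H]([Se]c2ccccc2)[C@@](C)(O)[C@@H](O)C[C@H]1C(C)=C | intermediate
5 | selenide 3β,4β-cyclic carbonate | C1[C@H]([Se]c2ccccc2)[C@@]3(C)OC(=O)O[C@H]3C[C@H]1C(C)=C | intermediate
6 | selenoxide methyl ketone (not isolated) | C1[C@H]([Se](=O)c2ccccc2)[C@@]3(C)OC(=O)O[C@H]3C[C@H]1C(C)=O | intermediate
7 | keto vinyl carbonate | C1=C[C@@]2(C)OC(=O)O[C@H]2C[C@H]1C(C)=O | intermediate
8 | N-methoxy-N-methyl-3-oxobutanamide | CC(=O)CC(=O)N(C)OC | starting material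
9 | (E)-N-methoxy-N-methyl-3-(pyrrolidin-1-yl)but-2-enamide | CON(C)C(=O)/C=C(\C)N1CCCC1 | intermediate
10 | C7-allylated enaminone (not isolated) | CON(C)C(=O)C(=C(C)N1CCCC1)[C@H]2C=C(C)[C@@H](O)C[C@H]2C(C)=O | intermediate
11 | cyclised enaminone ketol (not isolated) | CON(C)C(=O)C=1[C@H]2C=C(C)[C@@H](O)C[C@H]2[C@@](C)(O)CC=1N3CCCC3 | intermediate
12 | cis-decalin β-keto Weinreb amide | CON(C)C(=O)[C@@H]1[C@H]2C=C(C)[C@@H](O)C[C@H]2[C@@](C)(O)CC1=O | intermediate
13 | 3β,8α,10β-triol Weinreb amide | CON(C)C(=O)[C@@H]1[C@H]2C=C(C)[C@@H](O)C[C@H]2[C@@](C)(O)C[C@@H]1O | intermediate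
14 | 3β,8α,10β-triol 7α-methyl ketone | CC(=O)[C@@H]1[C@H]2C=C(C)[C@@H](O)C[C@H]2[C@@](C)(O)C[C@@H]1O | intermediate
15 | tris(trimethylsilyl) ether of 14 | CC(=O)[C@@H]1[C@H]2C=C(C)[C@@H](O[Si](C)(C)C)C[C@H]2[C@@](C)(O[Si](C)(C)C)C[C@@H]1O[Si](C)(C)C | intermediate
16 | tris-TMS enol triflate (not isolated) | C=C(OS(=O)(=O)C(F)(F)F)[C@@H]1[C@H]2C=C(C)[C@@H](O[Si](C)(C)C)C[C@H]2[C@@](C)(O[Si](C)(C)C)C[C@@H]1O[Si](C)(C)C | intermediate
17 | 3β,8α,10β-triol C11 enol triflate | C=C(OS(=O)(=O)C(F)(F)F)[C@@H]1[C@H]2C=C(C)[C@@H](O)C[C@H]2[C@@](C)(O)C[C@@H]1O | intermediate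
18 | 3β-acetate of 17 | C=C(OS(=O)(=O)C(F)(F)F)[C@@H]1[C@H]2C=C(C)[C@@H](OC(C)=O)C[C@H]2[C@@](C)(O)C[C@@H]1O | intermediate
19 | 2,2-dimethyl-4,7-dihydro-1,3-dioxepine | CC1(C)OCC=CCO1 | starting material
20 | (±)-trans-5,6-dibromo-2,2-dimethyl-1,3-dioxepane (one enantiomer drawn) | CC1(C)OC[C@@H](Br)[C@H](Br)CO1 | intermediate
21 | 5-bromo-2,2-dimethyl-4,7-dihydro-1,3-dioxepine | CC1(C)OCC=C(Br)CO1 | intermediate
22 | 2,2-dimethyl-4,7-dihydro-1,3-dioxepine-5-carboxylic acid | CC1(C)OCC=C(CO1)C(=O)O | intermediate
23 | Yamaguchi mixed anhydride (not isolated) | CC1(C)OCC=C(CO1)C(=O)OC(=O)c2c(Cl)cc(Cl)cc2Cl | intermediate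
24 | 8α-(dioxepine-5-carbonyloxy) 3β-acetate enol triflate | C=C(OS(=O)(=O)C(F)(F)F)[C@@H]1[C@H]2C=C(C)[C@@H](OC(C)=O)C[C@H]2[C@@](C)(O)C[C@@H]1OC(=O)C3=CCOC(C)(C)OC3 | intermediate
25 | acetonide-protected C12 acid | C=C(C(=O)O)[C@@H]1[C@H]2C=C(C)[C@@H](OC(C)=O)C[C@H]2[C@@](C)(O)C[C@@H]1OC(=O)C3=CCOC(C)(C)OC3 | intermediate
26 | CNP0468194.1 | C=C(C(=O)O)[C@@H]1[C@H]2C=C(C)[C@@H](OC(C)=O)C[C@H]2[C@@](C)(O)C[C@@H]1OC(=O)/C(=C/CO)CO | target

**Step count:** 18 steps in total. The longest linear sequence is 14 steps (steps 1–5, 7–12, 16–18).

**Steps most likely to fail**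

1. Step 7. Several processes may interfere:
   - The enaminone may attack the π-allyl slowly, or through nitrogen.
   - The π-allyl may collapse by β-hydride or vinylogous elimination, with aromatisation of ring A.
   - The enamine may fail to move to C9, the ketol may dehydrate, or C1 may epimerise.

   The fallback uses known chemistry, reverses the order of the two bonds, and sets out from 7. Compound 8 is turned with NaH, then n-BuLi (THF, −78 °C, LaCl3·2LiCl) into the sodium lithium dianion of 8 F1. This adds through its terminal carbon C9 to the C10 ketone (1,3-dicarbonyl dianion aldol), giving the δ-hydroxy-β-keto amide carbonate F2. In F2, C1 can no longer enolise; the C10 epimers are separated by chromatography. Pd(PPh3)4 in THF then closes C6–C7 by intramolecular Tsuji–Trost alkylation with loss of CO2, and the route is rejoined at 12.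

2. Step 5. Selenium may be over-oxidised, the selenenic acid may add to the new alkene, or the β,γ-unsaturated ketone may undergo base-induced conjugation or vinylogous loss of the carbonate. The fallback separates the two oxidations and sets out from 5.
   - H2O2 and pyridine in CH2Cl2 (0 → 23 °C) give the isopropenyl selenoxide F3, which eliminates to the isopropenyl vinyl carbonate F4.
   - Catalytic OsO4 with NMO dihydroxylates only the accessible, more electron-rich 1,1-disubstituted alkene, giving the side-chain 1,2-diol F5.
   - Buffered NaIO4 cleaves this diol under neutral conditions, and the route is rejoined at 7.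

3. Step 8. Facial selectivity at C8 may be poor, or reduction may run through the wrong C7 epimer. The fallback changes the control element from steric approach to intramolecular delivery. Me4NBH(OAc)3 in MeCN–AcOH at −20 °C binds the 10β-hydroxyl of 12 and hands its hydride to the β-face of C8 (hydroxyl-directed 1,3-anti reduction). It sets out from 12, rejoins the route at 13 and makes no new compound (F0).

Further compounds
F1 | step 7 | sodium lithium dianion of 8 | [Na+].[Li+].[CH2-]C(=O)[CH-]C(=O)N(C)OC
F2 | step 7 | δ-hydroxy-β-keto amide carbonate | C1=C[C@@]2(C)OC(=O)O[C@H]2C[C@H]1[C@@](C)(O)CC(=O)CC(=O)N(C)OC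
F3 | step 5 | isopropenyl selenoxide | C1[C@H]([Se](=O)c2ccccc2)[C@@]3(C)OC(=O)O[C@H]3C[C@H]1C(C)=C
F4 | step 5 | isopropenyl vinyl carbonate | C1=C[C@@]2(C)OC(=O)O[C@H]2C[C@H]1C(C)=C
F5 | step 5 | side-chain 1,2-diol | C1=C[C@@]2(C)OC(=O)O[C@H]2C[C@H]1C(C)(O)CO
F0 | step 8 | none | none
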